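Ring A is grown, not bought. Cutting C3a–C7a and C6–C7 reduces the 7-oxygenated 2,3-dihydrobenzofuran to a furan joined through C3–C2–O1 to an ethynyl ether. The feature exploited is the pair of adjacent oxygens on ring A, O1 on C7a and the oxygen on C7, next to the C3a–C7a fusion with the dihydrofuran ring. A single gold-catalysed cycloisomerisation closes both rings and releases the C7 phenol, while C2 and C3, set earlier by an Evans aldol reaction, stay untouched. The precursor is (1S,2R)-1-(3,4-dimethoxyphenyl)-2-(furan-2-yl)propyl ethynyl ether. The diol side chain is then attached at C5 by C–H borylation, thioester coupling and chelation-controlled reduction.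

Key step: step 9

Remark on the chemistry: the boron aldol reaction of the furylacetyl imide is assumed to follow the normal Z-enolate, syn-selective course of arylacetyl imides; the E geometry written for 14 is the one expected from anti addition and has no bearing on the outcome.

Step 1
Reactants: 1 2-(furan-2-yl)acetic acid; 2 (S)-4-benzyl-2-oxazolidinone
Product: 4 (S)-4-benzyl-3-[2-(furan-2-yl)acetyl]oxazolidin-2-one, via mixed pivalic anhydride 3 (not isolated)
Conditions: t-BuCOCl, Et3N, THF, −20 °C; then LiCl, 2, −20 °C → rt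
Reagents that add atoms: none
Why: N-acylation of an Evans oxazolidinone through a mixed pivalic anhydride is routine for arylacetic acids and avoids the ketene formation that an acid chloride would risk; no stereocentre is formed.

Step 2
Reactants: 4 (S)-4-benzyl-3-[2-(furan-2-yl)acetyl]oxazolidin-2-one; 5 3,4-dimethoxybenzaldehyde
Product: 8 (S)-4-benzyl-3-[(2R,3S)-3-(3,4-dimethoxyphenyl)-2-(furan-2-yl)-3-hydroxypropanoyl]oxazolidin-2-one, via Z-boron enolate 6 (not isolated), via boron aldolate 7 (not isolated)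
Conditions: Bu2BOTf, i-Pr2NEt, CH2Cl2, −78 → 0 °C; 5, −78 → 0 °C; then pH 7 buffer, MeOH, 30% H2O2, 0 °C
Reagents that add atoms: none
Why: In this Evans syn-aldol reaction, soft enolisation should give the Z-boron enolate 6, which adds to the aldehyde through a closed Zimmerman–Traxler chair on the face away from the benzyl group of the auxiliary, so that the auxiliary sets both the furyl-bearing carbon (R) and the carbinol carbon (S), the future C3 and C2 of the dihydrobenzofuran.

Step 3
Reactants: 8 (S)-4-benzyl-3-[(2R,3S)-3-(3,4-dimethoxyphenyl)-2-(furan-2-yl)-3-hydroxypropanoyl]oxazolidin-2-one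
Product: 9 (S)-4-benzyl-3-[(2R,3S)-3-(tert-butyldimethylsilyloxy)-3-(3,4-dimethoxyphenyl)-2-(furan-2-yl)propanoyl]oxazolidin-2-one
Conditions: TBSOTf, 2,6-lutidine, CH2Cl2, −78 → 0 °C
Reagents that add atoms: tert-butyldimethylsilyl triflate, CC(C)(C)[Si](C)(C)OS(=O)(=O)C(F)(F)F
Why: Silylation of the secondary alcohol with a silyl triflate and a hindered base is reliable and shuts off retro-aldol cleavage, fragmentation and oxetane formation in the hydride steps that follow; no stereocentre is touched.

Step 4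
Reactants: 9 (S)-4-benzyl-3-[(2R,3S)-3-(tert-butyldimethylsilyloxy)-3-(3,4-dimethoxyphenyl)-2-(furan-2-yl)propanoyl]oxazolidin-2-one
Product: 10 (2R,3S)-3-(tert-butyldimethylsilyloxy)-3-(3,4-dimethoxyphenyl)-2-(furan-2-yl)propan-1-ol
Conditions: LiBH4, MeOH (1 equiv), Et2O, 0 °C; then H2O
Reagents that add atoms: none
Why: Reductive cleavage of the N-acyl oxazolidinone by LiBH4 should give the primary alcohol and return the auxiliary, and the weakly basic medium should not enolise the furyl-bearing centre.

Step 5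
Reactants: 10 (2R,3S)-3-(tert-butyldimethylsilyloxy)-3-(3,4-dimethoxyphenyl)-2-(furan-2-yl)propan-1-ol
Product: 11 (2R,3S)-3-(tert-butyldimethylsilyloxy)-3-(3,4-dimethoxyphenyl)-2-(furan-2-yl)propyl 4-methylbenzenesulfonate
Conditions: TsCl, Et3N, DMAP (cat.), CH2Cl2, 0 °C → rt
Reagents that add atoms: 4-toluenesulfonyl chloride, Cc1ccc(cc1)S(=O)(=O)Cl
Why: Sulfonylation of the only free, primary hydroxyl (tosylation) activates that carbon for hydride displacement without touching a stereocentre.

Step 6
Reactants: 11 (2R,3S)-3-(tert-butyldimethylsilyloxy)-3-(3,4-dimethoxyphenyl)-2-(furan-2-yl)propyl 4-methylbenzenesulfonate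
Product: 12 tert-butyl{[(1S,2R)-1-(3,4-dimethoxyphenyl)-2-(furan-2-yl)propyl]oxy}dimethylsilane
Conditions: LiBHEt3, THF, 0 °C → rt; then H2O
Reagents that add atoms: none
Why: SN2 displacement of the primary tosylate by hydride (LiBHEt3 reduction) should turn the CH2OTs group into the future C3 methyl group, the silyl ether and the furan being inert to the reagent.

Step 7
Reactants: 12 tert-butyl{[(1S,2R)-1-(3,4-dimethoxyphenyl)-2-(furan-2-yl)propyl]oxy}dimethylsilane
Product: 13 (1S,2R)-1-(3,4-dimethoxyphenyl)-2-(furan-2-yl)propan-1-ol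
Conditions: Bu4NF, THF, rt
Reagents that add atoms: none
Why: Fluoride-induced desilylation frees the benzylic alcohol under basic, non-ionising conditions, so the carbinol centre keeps its configuration.

Step 8
Reactants: 13 (1S,2R)-1-(3,4-dimethoxyphenyl)-2-(furan-2-yl)propan-1-ol
Product: 17 (1S,2R)-1-(3,4-dimethoxyphenyl)-2-(furan-2-yl)propyl ethynyl ether, via dichlorovinyl ether 14 (not isolated), via chloroethynyl ether 15 (not isolated), via lithium acetylide 16 (not isolated)
Conditions: KH, THF, 0 °C → rt; Cl2C=CHCl, −50 °C → rt; then n-BuLi (2.5 equiv), −78 → −40 °C; MeOH, −78 °C; cold pH 8 work-up, basic alumina, used at once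
Reagents that add atoms: trichloroethylene, ClC=C(Cl)Cl
Why: In this Greene-type ynol ether synthesis the potassium alkoxide adds to dichloroacetylene generated from trichloroethylene to give 14, n-BuLi then effects β-elimination to 15 and chlorine–lithium exchange to 16, and methanol protonates 16; the carbinol C–O bond is never broken, so both stereocentres are retained.

Step 9
Reactants: 17 (1S,2R)-1-(3,4-dimethoxyphenyl)-2-(furan-2-yl)propyl ethynyl ether
Product: 20 (2S,3S)-2-(3,4-dimethoxyphenyl)-3-methyl-2,3-dihydrobenzofuran-7-ol, via oxepine 18 (not isolated), via arene oxide 19 (not isolated)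
Conditions: (Ph3P)AuNTf2 (3 mol %), 4 Å MS, CH2Cl2, −20 °C → rt
Reagents that add atoms: none
Why: Monovalent gold binds the ynol ether, whose oxygen makes the O-bearing alkyne carbon the electrophilic one; the C2=C3 bond of the furan adds there to give a catalyst-bound cyclopropyl gold carbene, the furan opens to a catalyst-bound Z-dienal carbene, the aldehyde oxygen closes onto the carbene carbon to give oxepine 18, and 18 contracts to arene oxide 19, which opens to phenol 20. The closest known reaction type is the gold-catalysed furan–yne phenol synthesis, which has been run on alkynyl ether tethers to give 7-hydroxy-2,3-dihydrobenzofurans. The dihydrofuran ring closes by 5-exo-dig attack of furan C2 on the future C7a (bond C3a–C7a); ring A closes by oxygen-to-carbene ring closure followed by 6π electrocyclisation of the oxepine, which makes the C6–C7 bond. No stereocentre is formed: C2 and C3 lie in the three-atom tether, no bond to either is broken, and their configuration is that of 17. The step needs regioselectivity twice: attack at the O-bearing alkyne carbon is secured by the polarisation of the ynol ether and by the tether length, and the hydroxyl ends on C7 because cleavage of the C6–O bond of 19 gives a cation delocalised onto C7a, where O1 stabilises it. Chemoselectivity for the furan over the dimethoxyphenyl ring follows from the far higher nucleophilicity of the furan, and cold, dry, acid-free conditions are meant to keep the benzylic O1–C2 bond from ionising.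

Step 10
Reactants: 20 (2S,3S)-2-(3,4-dimethoxyphenyl)-3-methyl-2,3-dihydrobenzofuran-7-ol
Product: 21 (2S,3S)-2-(3,4-dimethoxyphenyl)-7-methoxy-3-methyl-2,3-dihydrobenzofuran
Conditions: MeI, K2CO3, acetone, 50 °C
Reagents that add atoms: iodomethane, CI
Why: Williamson O-methylation of the phenoxide installs the C7 methoxy group under mildly basic conditions that leave the benzylic ether at C2 alone.

Step 11
Reactants: 21 (2S,3S)-2-(3,4-dimethoxyphenyl)-7-methoxy-3-methyl-2,3-dihydrobenzofuran
Product: 23 [(2S,3S)-2-(3,4-dimethoxyphenyl)-7-methoxy-3-methyl-2,3-dihydrobenzofuran-5-yl]boronic acid, via pinacol boronate 22 (not isolated)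
Conditions: [Ir(OMe)(cod)]2 (1.5 mol %), 4,4'-di-tert-butyl-2,2'-bipyridine (3 mol %), B2pin2 (1.0 equiv), THF, 80 °C; then NaIO4, THF/H2O, rt; then 1 M HCl, rt
Reagents that add atoms: bis(pinacolato)diboron, CC1(C)OB(OC1(C)C)B1OC(C)(C)C(C)(C)O1; water, O
Why: Sterically governed iridium-catalysed aromatic C–H borylation should pick C5–H, the only ring hydrogen without an ortho substituent (C4–H and C6–H are flanked by C3a and the C7 methoxy group, and every hydrogen of the dimethoxyphenyl ring has an ortho neighbour), and periodate cleavage of the pinacol ester then gives the boronic acid that the next coupling needs.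

Step 12
Reactants: 24 methyl (R)-lactate
Product: 25 methyl (R)-2-(tert-butyldimethylsilyloxy)propanoate
Conditions: TBSCl, imidazole, DMF, rt
Reagents that add atoms: tert-butyldimethylsilyl chloride, CC(C)(C)[Si](C)(C)Cl
Why: Standard silylation of a secondary alcohol with TBSCl and imidazole protects the hydroxyl without affecting the stereocentre.

Step 13
Reactants: 25 methyl (R)-2-(tert-butyldimethylsilyloxy)propanoate
Product: 26 S-phenyl (R)-2-(tert-butyldimethylsilyloxy)propanethioate
Conditions: AlMe3, PhSH, CH2Cl2, 0 °C → rt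
Reagents that add atoms: benzenethiol, Sc1ccccc1
Why: An aluminium thiolate made from AlMe3 and the thiol converts a methyl ester directly into the thioester (ester-to-thioester exchange) without base, so the α-silyloxy centre should stay intact.

Step 14
Reactants: 23 [(2S,3S)-2-(3,4-dimethoxyphenyl)-7-methoxy-3-methyl-2,3-dihydrobenzofuran-5-yl]boronic acid; 26 S-phenyl (R)-2-(tert-butyldimethylsilyloxy)propanethioate
Product: 27 (R)-2-(tert-butyldimethylsilyloxy)-1-[(2S,3S)-2-(3,4-dimethoxyphenyl)-7-methoxy-3-methyl-2,3-dihydrobenzofuran-5-yl]propan-1-one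
Conditions: Pd2(dba)3 (2.5 mol %), tri(2-furyl)phosphine (15 mol %), Cu(O2CC4H3S) (copper thiophene-2-carboxylate, 1.5 equiv), THF, 50 °C
Reagents that add atoms: none
Why: In the Liebeskind–Srogl ketone synthesis zerovalent palladium inserts into the C–S bond and the monovalent copper carboxylate takes up the thiolate while activating the boronic acid, all without added base, so the aryl ketone should form with the α-silyloxy centre unchanged.

Step 15
Reactants: 27 (R)-2-(tert-butyldimethylsilyloxy)-1-[(2S,3S)-2-(3,4-dimethoxyphenyl)-7-methoxy-3-methyl-2,3-dihydrobenzofuran-5-yl]propan-1-one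
Product: 28 (R)-1-[(2S,3S)-2-(3,4-dimethoxyphenyl)-7-methoxy-3-methyl-2,3-dihydrobenzofuran-5-yl]-2-hydroxypropan-1-one
Conditions: HF·pyridine, pyridine, THF, 0 °C → rt
Reagents that add atoms: none
Why: Buffered fluoride desilylation frees the α-hydroxyl without enolising the ketone, and doing it before the reduction means that no protecting group has to be removed once the acid-sensitive benzylic carbinol para to O1 exists.

Step 16
Reactants: 28 (R)-1-[(2S,3S)-2-(3,4-dimethoxyphenyl)-7-methoxy-3-methyl-2,3-dihydrobenzofuran-5-yl]-2-hydroxypropan-1-one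
Product: 29 (1S,2R)-1-[(2S,3S)-2-(3,4-dimethoxyphenyl)-7-methoxy-3-methyl-2,3-dihydrobenzofuran-5-yl]propane-1,2-diol
Conditions: Zn(BH4)2, Et2O/CH2Cl2, −20 → 0 °C; then H2O
Reagents that add atoms: none
Why: In this chelation-controlled reduction (Cram chelate model) zinc bridges the carbonyl oxygen and the α-hydroxyl, and hydride enters from the face of the chelate that carries H and not CH3 on the lactate-derived carbon, which should give the anti diol with the new benzylic centre S.

Compound list
1 | 2-(furan-2-yl)acetic acid | OC(=O)Cc1ccco1 | starting material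
2 | (S)-4-benzyl-2-oxazolidinone | O=C1N[C@@H](Cc2ccccc2)CO1 | starting material
3 | 2-(furan-2-yl)acetic pivalic anhydride (formed in the flask) | CC(C)(C)C(=O)OC(=O)Cc1ccco1 | intermediate
4 | (S)-4-benzyl-3-[2-(furan-2-yl)acetyl]oxazolidin-2-one | O=C(Cc1ccco1)N2[C@@H](Cc3ccccc3)COC2=O | intermediate
5 | 3,4-dimethoxybenzaldehyde | COc1ccc(C=O)cc1OC | starting material
6 | Z-dibutylboron enolate of 4, (S)-4-benzyl-3-[(Z)-1-(dibutylboryloxy)-2-(furan-2-yl)ethenyl]oxazolidin-2-one (formed in the flask) | CCCCB(CCCC)O/C(=C\c1ccco1)N2[C@@H](Cc3ccccc3)COC2=O | intermediate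
7 | O-dibutylboryl aldolate of 8 (formed in the flask) | COc1ccc([C@@H](OB(CCCC)CCCC)[C@@H](C(=O)N2[C@@H](Cc3ccccc3)COC2=O)c4ccco4)cc1OC | intermediate
8 | (S)-4-benzyl-3-[(2R,3S)-3-(3,4-dimethoxyphenyl)-2-(furan-2-yl)-3-hydroxypropanoyl]oxazolidin-2-one | COc1ccc([C@@H](O)[C@@H](C(=O)N2[C@@H](Cc3ccccc3)COC2=O)c4ccco4)cc1OC | intermediate
9 | (S)-4-benzyl-3-[(2R,3S)-3-(tert-butyldimethylsilyloxy)-3-(3,4-dimethoxyphenyl)-2-(furan-2-yl)propanoyl]oxazolidin-2-one | COc1ccc([C@@H](O[Si](C)(C)C(C)(C)C)[C@@H](C(=O)N2[C@@H](Cc3ccccc3)COC2=O)c4ccco4)cc1OC | intermediate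
10 | (2R,3S)-3-(tert-butyldimethylsilyloxy)-3-(3,4-dimethoxyphenyl)-2-(furan-2-yl)propan-1-ol | COc1ccc([C@@H](O[Si](C)(C)C(C)(C)C)[C@@H](CO)c2ccco2)cc1OC | intermediate
11 | (2R,3S)-3-(tert-butyldimethylsilyloxy)-3-(3,4-dimethoxyphenyl)-2-(furan-2-yl)propyl 4-methylbenzenesulfonate | COc1ccc([C@@H](O[Si](C)(C)C(C)(C)C)[C@@H](COS(=O)(=O)c2ccc(C)cc2)c3ccco3)cc1OC | intermediate
12 | tert-butyl{[(1S,2R)-1-(3,4-dimethoxyphenyl)-2-(furan-2-yl)propyl]oxy}dimethylsilane | COc1ccc([C@@H](O[Si](C)(C)C(C)(C)C)[C@@H](C)c2ccco2)cc1OC | intermediate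
13 | (1S,2R)-1-(3,4-dimethoxyphenyl)-2-(furan-2-yl)propan-1-ol | COc1ccc([C@@H](O)[C@@H](C)c2ccco2)cc1OC | intermediate
14 | (E)-1,2-dichloroethenyl (1S,2R)-1-(3,4-dimethoxyphenyl)-2-(furan-2-yl)propyl ether (formed in the flask) | COc1ccc([C@@H](O/C(Cl)=C\Cl)[C@@H](C)c2ccco2)cc1OC | intermediate
15 | chloroethynyl (1S,2R)-1-(3,4-dimethoxyphenyl)-2-(furan-2-yl)propyl ether (formed in the flask) | COc1ccc([C@@H](OC#CCl)[C@@H](C)c2ccco2)cc1OC | intermediate
16 | {[(1S,2R)-1-(3,4-dimethoxyphenyl)-2-(furan-2-yl)propoxy]ethynyl}lithium (formed in the flask) | COc1ccc([C@@H](OC#C[Li])[C@@H](C)c2ccco2)cc1OC | intermediate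
17 | (1S,2R)-1-(3,4-dimethoxyphenyl)-2-(furan-2-yl)propyl ethynyl ether | COc1ccc([C@@H](OC#C)[C@@H](C)c2ccco2)cc1OC | intermediate
18 | oxepine valence tautomer of 19: (2S,3S)-2-aryl-3-methyl-2,3-dihydrofuran ring fused through C3a–C7a to an oxepine whose oxygen bridges C6 and C7 (formed in the flask) | COc1ccc([C@H]2OC3=COC=CC=C3[C@@H]2C)cc1OC | intermediate
19 | (2S,3S)-2-(3,4-dimethoxyphenyl)-3-methyl-2,3,6,7-tetrahydrobenzofuran 6,7-oxide, epoxide configuration not defined (formed in the flask) | COc1ccc([C@H]2OC3=C(C=CC4OC43)[C@@H]2C)cc1OC | intermediate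
20 | (2S,3S)-2-(3,4-dimethoxyphenyl)-3-methyl-2,3-dihydrobenzofuran-7-ol | COc1ccc([C@H]2Oc3c(O)cccc3[C@@H]2C)cc1OC | intermediate
21 | (2S,3S)-2-(3,4-dimethoxyphenyl)-7-methoxy-3-methyl-2,3-dihydrobenzofuran | COc1ccc([C@H]2Oc3c(OC)cccc3[C@@H]2C)cc1OC | intermediate
22 | 2-[(2S,3S)-2-(3,4-dimethoxyphenyl)-7-methoxy-3-methyl-2,3-dihydrobenzofuran-5-yl]-4,4,5,5-tetramethyl-1,3,2-dioxaborolane (formed in the flask) | COc1ccc([C@H]2Oc3c(OC)cc(B4OC(C)(C)C(C)(C)O4)cc3[C@@H]2C)cc1OC | intermediate
23 | [(2S,3S)-2-(3,4-dimethoxyphenyl)-7-methoxy-3-methyl-2,3-dihydrobenzofuran-5-yl]boronic acid | COc1ccc([C@H]2Oc3c(OC)cc(B(O)O)cc3[C@@H]2C)cc1OC | intermediate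
24 | methyl (R)-lactate | C[C@@H](O)C(=O)OC | starting material
25 | methyl (R)-2-(tert-butyldimethylsilyloxy)propanoate | C[C@@H](O[Si](C)(C)C(C)(C)C)C(=O)OC | intermediate
26 | S-phenyl (R)-2-(tert-butyldimethylsilyloxy)propanethioate | C[C@@H](O[Si](C)(C)C(C)(C)C)C(=O)Sc1ccccc1 | intermediate
27 | (R)-2-(tert-butyldimethylsilyloxy)-1-[(2S,3S)-2-(3,4-dimethoxyphenyl)-7-methoxy-3-methyl-2,3-dihydrobenzofuran-5-yl]propan-1-one | COc1ccc([C@H]2Oc3c(OC)cc(C(=O)[C@@H](C)O[Si](C)(C)C(C)(C)C)cc3[C@@H]2C)cc1OC | intermediate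
28 | (R)-1-[(2S,3S)-2-(3,4-dimethoxyphenyl)-7-methoxy-3-methyl-2,3-dihydrobenzofuran-5-yl]-2-hydroxypropan-1-one | COc1ccc([C@H]2Oc3c(OC)cc(C(=O)[C@@H](C)O)cc3[C@@H]2C)cc1OC | intermediate
29 | (1S,2R)-1-[(2S,3S)-2-(3,4-dimethoxyphenyl)-7-methoxy-3-methyl-2,3-dihydrobenzofuran-5-yl]propane-1,2-diol | COc1ccc([C@H]2Oc3c(OC)cc([C@H](O)[C@@H](C)O)cc3[C@@H]2C)cc1OC | target

Total step count: 16. Longest linear sequence: 14 steps (steps 1 to 11, then 14 to 16); steps 12 and 13 form the two-step side branch to thioester 26.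

Steps most likely to fail

Step 9. Once gold has activated the ynol ether, the benzylic O1–C2 bond may ionise (the dimethoxybenzylic cation is well stabilised), which would strip the alkynyl group or scramble C2; trace water may hydrate the ynol ether; and furan C3 may attack in place of C2. The fallback builds ring A from a benzene building block and closes the O1–C2 bond last; it sets out from auxiliary 2 and aldehyde 5 and comes back to the route at 21. Commercial 2-allyl-6-methoxyphenol would be protected with MOMCl and i-Pr2NEt to give 1-allyl-3-methoxy-2-(methoxymethoxy)benzene F1. Permanganate–periodate cleavage of the alkene (NaIO4, catalytic KMnO4, K2CO3, t-BuOH/H2O) should give 2-[3-methoxy-2-(methoxymethoxy)phenyl]acetic acid F2. Acylation of 2 under the conditions of step 1 would give (S)-4-benzyl-3-{2-[3-methoxy-2-(methoxymethoxy)phenyl]acetyl}oxazolidin-2-one F3, and the boron aldol reaction with 5 under the conditions of step 2 should give the syn adduct (S)-4-benzyl-3-{(2S,3S)-3-(3,4-dimethoxyphenyl)-3-hydroxy-2-[3-methoxy-2-(methoxymethoxy)phenyl]propanoyl}oxazolidin-2-one F4. The operations of steps 3 to 6 would then give in turn the silyl ether F5, (2R,3S)-3-(tert-butyldimethylsilyloxy)-3-(3,4-dimethoxyphenyl)-2-[3-methoxy-2-(methoxymethoxy)phenyl]propan-1-ol F6, its 4-methylbenzenesulfonate F7 and tert-butyl({(1S,2S)-1-(3,4-dimethoxyphenyl)-2-[3-methoxy-2-(methoxymethoxy)phenyl]propyl}oxy)dimethylsilane F8. Finally CF3CO2H in CH2Cl2 at 0 °C should remove the MOM and silyl groups, ionise the benzylic position and let the phenol close the ring to the trans compound 21, the C3 centre from the aldol step dictating the configuration at C2.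

Step 8. The potassium alkoxide may fragment, or the ethynyl ether may be lost after it forms, by acid-catalysed hydration during work-up or by sigmatropic rearrangement on warming. The fallback reaches the same ynol ether from a formate by dibromo-olefination; it sets out from 13 and comes back at 17. Formylation of 13 with acetic formic anhydride and pyridine would give (1S,2R)-1-(3,4-dimethoxyphenyl)-2-(furan-2-yl)propyl formate F9. Olefination of the formate with CBr4 and PPh3 in CH2Cl2 should give 2,2-dibromoethenyl (1S,2R)-1-(3,4-dimethoxyphenyl)-2-(furan-2-yl)propyl ether F10. n-BuLi (2.2 equiv, THF, −78 °C) would then convert F10 by bromine–lithium exchange and 1,2-shift into acetylide 16, which methanol protonates to 17.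

Step 14. Transmetalation of the electron-rich boronic acid may be slow, so that protodeboronation or thioester decomposition wins. The fallback makes the same ketone by aryllithium addition to a Weinreb amide; it sets out from 23 and 25 and comes back at 27. Bromodeboronation of 23 with CuBr2 in MeOH/H2O should give (2S,3S)-5-bromo-2-(3,4-dimethoxyphenyl)-7-methoxy-3-methyl-2,3-dihydrobenzofuran F11, and n-BuLi in THF at −78 °C would turn it into [(2S,3S)-2-(3,4-dimethoxyphenyl)-7-methoxy-3-methyl-2,3-dihydrobenzofuran-5-yl]lithium F12. Ester 25 would be converted with MeNH(OMe)·HCl and i-PrMgCl into (R)-2-(tert-butyldimethylsilyloxy)-N-methoxy-N-methylpropanamide F13, and addition of F12 to F13 should give 27 after aqueous work-up.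

Further compounds
F1 | step 9 | 1-allyl-3-methoxy-2-(methoxymethoxy)benzene | C=CCc1cccc(OC)c1OCOC
F2 | step 9 | 2-[3-methoxy-2-(methoxymethoxy)phenyl]acetic acid | OC(=O)Cc1cccc(OC)c1OCOC
F3 | step 9 | (S)-4-benzyl-3-{2-[3-methoxy-2-(methoxymethoxy)phenyl]acetyl}oxazolidin-2-one | COCOc1c(OC)cccc1CC(=O)N3[C@@H](Cc2ccccc2)COC3=O
F4 | step 9 | (S)-4-benzyl-3-{(2S,3S)-3-(3,4-dimethoxyphenyl)-3-hydroxy-2-[3-methoxy-2-(methoxymethoxy)phenyl]propanoyl}oxazolidin-2-one | COc1ccc([C@@H](O)[C@@H](C(=O)N2[C@@H](Cc3ccccc3)COC2=O)c4cccc(OC)c4OCOC)cc1OC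
F5 | step 9 | (S)-4-benzyl-3-{(2S,3S)-3-(tert-butyldimethylsilyloxy)-3-(3,4-dimethoxyphenyl)-2-[3-methoxy-2-(methoxymethoxy)phenyl]propanoyl}oxazolidin-2-one | COc1ccc([C@@H](O[Si](C)(C)C(C)(C)C)[C@@H](C(=O)N2[C@@H](Cc3ccccc3)COC2=O)c4cccc(OC)c4OCOC)cc1OC
F6 | step 9 | (2R,3S)-3-(tert-butyldimethylsilyloxy)-3-(3,4-dimethoxyphenyl)-2-[3-methoxy-2-(methoxymethoxy)phenyl]propan-1-ol | COc1ccc([C@@H](O[Si](C)(C)C(C)(C)C)[C@@H](CO)c2cccc(OC)c2OCOC)cc1OC
F7 | step 9 | (2R,3S)-3-(tert-butyldimethylsilyloxy)-3-(3,4-dimethoxyphenyl)-2-[3-methoxy-2-(methoxymethoxy)phenyl]propyl 4-methylbenzenesulfonate | COc1ccc([C@@H](O[Si](C)(C)C(C)(C)C)[C@@H](COS(=O)(=O)c2ccc(C)cc2)c3cccc(OC)c3OCOC)cc1OC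
F8 | step 9 | tert-butyl({(1S,2S)-1-(3,4-dimethoxyphenyl)-2-[3-methoxy-2-(methoxymethoxy)phenyl]propyl}oxy)dimethylsilane | COc1ccc([C@@H](O[Si](C)(C)C(C)(C)C)[C@@H](C)c2cccc(OC)c2OCOC)cc1OC
F9 | step 8 | (1S,2R)-1-(3,4-dimethoxyphenyl)-2-(furan-2-yl)propyl formate | COc1ccc([C@@H](OC=O)[C@@H](C)c2ccco2)cc1OC
F10 | step 8 | 2,2-dibromoethenyl (1S,2R)-1-(3,4-dimethoxyphenyl)-2-(furan-2-yl)propyl ether | COc1ccc([C@@H](OC=C(Br)Br)[C@@H](C)c2ccco2)cc1OC
F11 | step 14 | (2S,3S)-5-bromo-2-(3,4-dimethoxyphenyl)-7-methoxy-3-methyl-2,3-dihydrobenzofuran | COc1ccc([C@H]2Oc3c(OC)cc(Br)cc3[C@@H]2C)cc1OC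
F12 | step 14 | [(2S,3S)-2-(3,4-dimethoxyphenyl)-7-methoxy-3-methyl-2,3-dihydrobenzofuran-5-yl]lithium | COc1ccc([C@H]2Oc3c(OC)cc([Li])cc3[C@@H]2C)cc1OC
F13 | step 14 | (R)-2-(tert-butyldimethylsilyloxy)-N-methoxy-N-methylpropanamide | C[C@@H](O[Si](C)(C)C(C)(C)C)C(=O)N(C)OC
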